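## Retrosynthetic overview

1. Target ⇐ 10-O-TES ether ⇐ C3 ketone by oxidation of a macrocyclic allylic alcohol; the 10-membered carbocycle is closed last, at C3–C4, by intramolecular Nozaki–Hiyama–Kishi coupling of a (Z)-vinyl iodide with an α,β-epoxy aldehyde.
2. C8 isobutyrate ⇐ Mitsunobu esterification with inversion of the (8S)-alcohol that the fragment union delivers.
3. Key C7–C8 bond: intermolecular Zn-Barbier carbonyl allylation of a C8 aldehyde (C8–C10, C1–C3, C14) with a 3-(bromomethyl)butenolide (C4–C7, C11–C13, C15). It creates the trans α-methylene-γ-lactone together with C7 and C8.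
4. Aldehyde fragment: two Sharpless epoxidations starting from methallyl alcohol (C10 via 2-methylglycidol, then the trans C1/C2 oxirane).
5. Butenolide fragment: (R)-solketal, Stork–Zhao (Z)-iodo-olefination, ring-closing metathesis. Ring order: oxirane and butenolide in separate fragments, then the carbocycle.

Assumption: short-lived organometallic, ylide-adduct and phosphonium species formed under Barbier, NHK, Wittig and Mitsunobu conditions are treated as mechanistic intermediates without compound numbers; atom labels C1–C15 follow germacrane numbering of the target (oxirane C1/C2, ketone C3, C4=C5, lactone O on C6, ester on C8, carbinol C10, methylene C13).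

## Route

Step 1
Reactants: 1 2-methylprop-2-en-1-ol
Product: 2 [(2S)-2-methyloxiran-2-yl]methanol
Conditions: Ti(OiPr)4 (5 mol%), L-(+)-DIPT (6 mol%), t-BuOOH, 3 Å MS, CH2Cl2, −20 °C
Reagents that add atoms: tert-butyl hydroperoxide, CC(C)(C)OO
Why: Sharpless asymmetric epoxidation, in which L-(+)-tartrate gives the (2S)-epoxy alcohol (same facial sense as allyl alcohol to (S)-glycidol) and so sets the future C10.

Step 2
Reactants: 2 [(2S)-2-methyloxiran-2-yl]methanol
Product: 3 (2R)-2-methylpent-4-ene-1,2-diol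
Conditions: CH2=CHMgBr (3 eq), CuI (10 mol%), THF, −40 → 0 °C; H2O/NH4Cl work-up
Reagents that add atoms: vinylmagnesium bromide, C=C[Mg]Br
Why: Copper-catalysed SN2 epoxide opening at the unhindered CH2 terminus leaves the quaternary C–O bond untouched, so the configuration is retained (S→R is only a CIP priority change).

Step 3
Reactants: 3 (2R)-2-methylpent-4-ene-1,2-diol
Product: 5 ethyl (2E,4R)-4-hydroxy-4-methylhepta-2,6-dienoate, via hydroxy aldehyde 4 (not isolated)
Conditions: IBX (1.3 eq), Ph3P=CHCO2Et (1.5 eq), DMSO, rt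
Reagents that add atoms: ethyl (triphenylphosphoranylidene)acetate, CCOC(=O)C=P(c1ccccc1)(c1ccccc1)c1ccccc1
Why: IBX oxidises the primary alcohol of a 1,2-diol without glycol cleavage, and the non-enolisable α-hydroxy aldehyde is trapped in the same flask by a stabilised-ylide Wittig reaction that gives the (E)-enoate.

Step 4
Reactants: 5 ethyl (2E,4R)-4-hydroxy-4-methylhepta-2,6-dienoate
Product: 6 ethyl (2E,4R)-4-methyl-4-[(triethylsilyl)oxy]hepta-2,6-dienoate
Conditions: TESOTf (1.3 eq), 2,6-lutidine (2 eq), CH2Cl2, −78 → 0 °C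
Reagents that add atoms: triethylsilyl trifluoromethanesulfonate, CC[Si](CC)(CC)OS(=O)(=O)C(F)(F)F
Why: Silyl triflate silylation is strong enough for a tertiary alcohol and masks C10–OH before the hydroxyl-directed epoxidation and all later steps.

Step 5
Reactants: 6 ethyl (2E,4R)-4-methyl-4-[(triethylsilyl)oxy]hepta-2,6-dienoate
Product: 7 (2E,4R)-4-methyl-4-[(triethylsilyl)oxy]hepta-2,6-dien-1-ol
Conditions: DIBAL-H (2.4 eq), CH2Cl2, −78 °C; Rochelle salt
Reagents that add atoms: none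
Why: DIBAL 1,2-reduction of the enoate gives the (E)-allylic alcohol without touching the silyl ether or the alkenes.

Step 6
Reactants: 7 (2E,4R)-4-methyl-4-[(triethylsilyl)oxy]hepta-2,6-dien-1-ol
Product: 8 {(2S,3R)-3-[(2R)-2-[(triethylsilyl)oxy]pent-4-en-2-yl]oxiran-2-yl}methanol
Conditions: Ti(OiPr)4 (10 mol%), L-(+)-DIPT (12 mol%), t-BuOOH, 4 Å MS, CH2Cl2, −20 °C
Reagents that add atoms: tert-butyl hydroperoxide, CC(C)(C)OO
Why: Sharpless asymmetric epoxidation under reagent control, where L-(+)-tartrate gives the (2S)-epoxy alcohol (as (E)-hex-2-enol gives 2S,3S), the E-alkene gives the trans oxirane (C1/C2 of the target), and the undirected terminal alkene is untouched.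

Step 7
Reactants: 8 {(2S,3R)-3-[(2R)-2-[(triethylsilyl)oxy]pent-4-en-2-yl]oxiran-2-yl}methanol
Product: 9 triethyl{[(2R)-2-[(2R,3S)-3-{[(4-methoxybenzyl)oxy]methyl}oxiran-2-yl]pent-4-en-2-yl]oxy}silane
Conditions: NaH, PMBCl, Bu4NI (cat.), THF/DMF, 0 °C
Reagents that add atoms: 4-methoxybenzyl chloride, COc1ccc(CCl)cc1
Why: Williamson etherification of the primary alkoxide at 0 °C is faster than Payne rearrangement and installs a group orthogonal to the TES ether.

Step 8
Reactants: 9 triethyl{[(2R)-2-[(2R,3S)-3-{[(4-methoxybenzyl)oxy]methyl}oxiran-2-yl]pent-4-en-2-yl]oxy}silane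
Product: 10 (3R)-3-[(2R,3S)-3-{[(4-methoxybenzyl)oxy]methyl}oxiran-2-yl]-3-[(triethylsilyl)oxy]butanal
Conditions: OsO4 (2 mol%), NaIO4 (4 eq), 2,6-lutidine, dioxane/H2O 3:1, rt
Reagents that add atoms: osmium tetroxide (catalytic, oxygen ultimately from periodate), O=[Os](=O)(=O)=O; sodium periodate, [Na+].[O-]I(=O)(=O)=O
Why: Lemieux–Johnson oxidative cleavage of the only alkene under lutidine buffering gives the C8 aldehyde and spares oxirane, PMB and TES groups.

Step 9
Reactants: 11 [(4R)-2,2-dimethyl-1,3-dioxolan-4-yl]methanol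
Product: 12 (4S)-2,2-dimethyl-1,3-dioxolane-4-carbaldehyde
Conditions: (COCl)2, DMSO, CH2Cl2, −78 °C; Et3N; used crude
Reagents that add atoms: none
Why: Swern oxidation gives glyceraldehyde acetonide without epimerisation (R→S is only a CIP change).

Step 10
Reactants: 12 (4S)-2,2-dimethyl-1,3-dioxolane-4-carbaldehyde
Product: 13 (4R)-4-[(1Z)-2-iodoprop-1-en-1-yl]-2,2-dimethyl-1,3-dioxolane
Conditions: EtPPh3I, n-BuLi, THF, rt; I2, −78 °C; NaHMDS, −20 °C; then 12, −78 → −20 °C
Reagents that add atoms: ethyltriphenylphosphonium iodide, CC[P+](c1ccccc1)(c1ccccc1)c1ccccc1.[I-]; iodine, II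
Why: Stork–Zhao-type Wittig olefination with the α-iodoethylidene ylide goes through the kinetic cis-oxaphosphetane to the (Z)-iodoalkene (C6 cis to I), and the low temperature protects the α-alkoxy stereocentre.

Step 11
Reactants: 13 (4R)-4-[(1Z)-2-iodoprop-1-en-1-yl]-2,2-dimethyl-1,3-dioxolane
Product: 14 (2R,3Z)-4-iodopent-3-ene-1,2-diol
Conditions: AcOH/H2O 4:1, rt
Reagents that add atoms: none
Why: Mild acid-catalysed acetal hydrolysis frees the diol without ionising the allylic C–O bond.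

Step 12
Reactants: 14 (2R,3Z)-4-iodopent-3-ene-1,2-diol
Product: 16 (2R)-2-[(1Z)-2-iodoprop-1-en-1-yl]oxirane, via primary tosylate 15 (not isolated)
Conditions: TsCl (1.05 eq), Et3N, Bu2SnO (2 mol%), CH2Cl2, 0 °C; then K2CO3, MeOH, rt
Reagents that add atoms: none
Why: Tin-catalysed selective primary tosylation followed by intramolecular Williamson closure displaces only the primary carbon, so the carbinol stereocentre is retained.

Step 13
Reactants: 16 (2R)-2-[(1Z)-2-iodoprop-1-en-1-yl]oxirane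
Product: 17 (3S,4Z)-5-iodohexa-1,4-dien-3-ol
Conditions: Me3S+ I− (3 eq), n-BuLi (2.9 eq), THF, −10 °C; then 16, −10 → 10 °C
Reagents that add atoms: trimethylsulfonium iodide, C[S+](C)C.[I-]
Why: One-carbon homologation of a terminal epoxide to an allylic alcohol with excess dimethylsulfonium methylide (SN2 opening at CH2, then ylide-mediated loss of Me2S) does not involve the stereocentre (R→S is a CIP change).

Step 14
Reactants: 17 (3S,4Z)-5-iodohexa-1,4-dien-3-ol; 18 2-(bromomethyl)prop-2-enoic acid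
Product: 19 (3S,4Z)-5-iodohexa-1,4-dien-3-yl 2-(bromomethyl)prop-2-enoate
Conditions: DCC, DMAP (5 mol%), CH2Cl2, −20 → 0 °C
Reagents that add atoms: none
Why: Steglich esterification at low temperature and low DMAP loading acylates the secondary alcohol without SN2′ attack on the allylic bromide.

Step 15
Reactants: 19 (3S,4Z)-5-iodohexa-1,4-dien-3-yl 2-(bromomethyl)prop-2-enoate
Product: 20 (5S)-3-(bromomethyl)-5-[(1Z)-2-iodoprop-1-en-1-yl]furan-2(5H)-one
Conditions: Grubbs II (5 mol%), CH2Cl2 (5 mM), 40 °C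
Reagents that add atoms: none
Why: Ring-closing metathesis between the vinyl group and the 1,1-disubstituted acrylate closes the five-membered butenolide, while the trisubstituted iodoalkene is inert to the catalyst.

Step 16
Reactants: 10 (3R)-3-[(2R,3S)-3-{[(4-methoxybenzyl)oxy]methyl}oxiran-2-yl]-3-[(triethylsilyl)oxy]butanal; 20 (5S)-3-(bromomethyl)-5-[(1Z)-2-iodoprop-1-en-1-yl]furan-2(5H)-one
Product: 21 (4R,5S)-4-{(1S,3R)-1-hydroxy-3-[(2R,3S)-3-{[(4-methoxybenzyl)oxy]methyl}oxiran-2-yl]-3-[(triethylsilyl)oxy]butyl}-5-[(1Z)-2-iodoprop-1-en-1-yl]-3-methylideneoxolan-2-one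
Conditions: Zn dust, THF/sat. aq NH4Cl 2:1, 0 °C → rt
Reagents that add atoms: none
Why: Zinc-mediated Barbier carbonyl allylation, in which zinc inserts only into the allylic C–Br bond; the cyclic (E-locked) allylzinc attacks through its γ-carbon (C7) anti to the C6 substituent in a chair Zimmerman–Traxler transition state with the aldehyde chain equatorial, which gives the trans α-methylene lactone and the 7,8-anti (8S) carbinol.

Step 17
Reactants: 21 (the (8S)-alcohol from step 16)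
Product: 22 (1R,3R)-1-{(2S,3R)-2-[(1Z)-2-iodoprop-1-en-1-yl]-4-methylidene-5-oxooxolan-3-yl}-3-[(2R,3S)-3-{[(4-methoxybenzyl)oxy]methyl}oxiran-2-yl]-3-[(triethylsilyl)oxy]butyl 2-methylpropanoate
Conditions: PPh3, DIAD, i-PrCO2H, toluene, 0 °C → rt
Reagents that add atoms: 2-methylpropanoic acid, CC(C)C(=O)O
Why: Mitsunobu esterification displaces the activated C8 oxygen by isobutyrate in an SN2 step, inverting 8S to the required 8R and installing the ester in one operation.

Step 18
Reactants: 22 (the C8 isobutyrate PMB ether)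
Product: 23 (1R,3R)-3-[(2R,3S)-3-(hydroxymethyl)oxiran-2-yl]-1-{(2S,3R)-2-[(1Z)-2-iodoprop-1-en-1-yl]-4-methylidene-5-oxooxolan-3-yl}-3-[(triethylsilyl)oxy]butyl 2-methylpropanoate
Conditions: DDQ (1.5 eq), CH2Cl2/pH 7 buffer 10:1, 0 °C
Reagents that add atoms: none
Why: Oxidative PMB cleavage under neutral buffered conditions frees the C3 alcohol without affecting the oxirane, TES ether, vinyl iodide, ester or methylene lactone.

Step 19
Reactants: 23 (the C3 primary alcohol)
Product: 24 (1R,3R)-3-[(2R,3R)-3-formyloxiran-2-yl]-1-{(2S,3R)-2-[(1Z)-2-iodoprop-1-en-1-yl]-4-methylidene-5-oxooxolan-3-yl}-3-[(triethylsilyl)oxy]butyl 2-methylpropanoate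
Conditions: DMP (1.5 eq), pyridine, CH2Cl2, 0 °C → rt; used at once
Reagents that add atoms: none
Why: Buffered Dess–Martin oxidation gives the α,β-epoxy aldehyde, whose α-carbon is an oxirane carbon and does not epimerise.

Step 20
Reactants: 24 (the epoxy aldehyde vinyl iodide)
Product: 25 (1R,2S,3RS,4Z,6R,7R,8R,10R)-1,2-epoxy-3-hydroxy-8-(2-methylpropanoyloxy)-10-[(triethylsilyl)oxy]germacra-4,11(13)-dien-12,6-olide
Conditions: CrCl2 (10 eq), NiCl2 (0.1 eq), degassed DMSO (2 mM, slow addition), rt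
Reagents that add atoms: none
Why: Intramolecular Nozaki–Hiyama–Kishi coupling forms C3–C4 and the 10-membered ring with retention of the (Z)-alkenyl geometry, tolerating ester, lactone and silyl ether; the C3 epimer mixture is irrelevant because C3 is oxidised next.

Step 21
Reactants: 25 (the macrocyclic C3 alcohol, both epimers)
Product: 26 (1R,2R,4Z,6R,7R,8R,10R)-1,2-epoxy-8-(2-methylpropanoyloxy)-3-oxo-10-[(triethylsilyl)oxy]germacra-4,11(13)-dien-12,6-olide
Conditions: DMP (2 eq), pyridine, CH2Cl2, rt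
Reagents that add atoms: none
Why: Dess–Martin oxidation of the allylic, α-epoxy carbinol converges both epimers to the (Z)-enone epoxy ketone under non-basic conditions.

Step 22
Reactants: 26 (the 10-O-TES ether of the target)
Product: 27 (1R,2R,4Z,6R,7R,8R,10R)-1,2-epoxy-10-hydroxy-8-(2-methylpropanoyloxy)-3-oxogermacra-4,11(13)-dien-12,6-olide
Conditions: HF·pyridine, excess pyridine, THF, 0 °C → rt
Reagents that add atoms: none
Why: Buffered fluoride desilylation removes the tertiary TES ether without base (no Payne rearrangement, no attack on the methylene lactone) and without opening the electron-poor oxirane.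

## Compound list

1 | 2-methylprop-2-en-1-ol | C=C(C)CO | starting material
2 | [(2S)-2-methyloxiran-2-yl]methanol | C[C@]1(CO)CO1 | intermediate
3 | (2R)-2-methylpent-4-ene-1,2-diol | C=CC[C@@](C)(O)CO | intermediate
4 | (2R)-2-hydroxy-2-methylpent-4-enal | C=CC[C@@](C)(O)C=O | intermediate
5 | ethyl (2E,4R)-4-hydroxy-4-methylhepta-2,6-dienoate | C=CC[C@@](C)(O)/C=C/C(=O)OCC | intermediate
6 | ethyl (2E,4R)-4-methyl-4-[(triethylsilyl)oxy]hepta-2,6-dienoate | C=CC[C@@](C)(O[Si](CC)(CC)CC)/C=C/C(=O)OCC | intermediate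
7 | (2E,4R)-4-methyl-4-[(triethylsilyl)oxy]hepta-2,6-dien-1-ol | C=CC[C@@](C)(O[Si](CC)(CC)CC)/C=C/CO | intermediate
8 | {(2S,3R)-3-[(2R)-2-[(triethylsilyl)oxy]pent-4-en-2-yl]oxiran-2-yl}methanol | C=CC[C@@](C)(O[Si](CC)(CC)CC)[C@@H]1O[C@H]1CO | intermediate
9 | triethyl{[(2R)-2-[(2R,3S)-3-{[(4-methoxybenzyl)oxy]methyl}oxiran-2-yl]pent-4-en-2-yl]oxy}silane | C=CC[C@@](C)(O[Si](CC)(CC)CC)[C@@H]1O[C@H]1COCc1ccc(OC)cc1 | intermediate
10 | (3R)-3-[(2R,3S)-3-{[(4-methoxybenzyl)oxy]methyl}oxiran-2-yl]-3-[(triethylsilyl)oxy]butanal | O=CC[C@@](C)(O[Si](CC)(CC)CC)[C@@H]1O[C@H]1COCc1ccc(OC)cc1 | intermediate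
11 | [(4R)-2,2-dimethyl-1,3-dioxolan-4-yl]methanol ((R)-solketal) | CC1(C)OC[C@@H](CO)O1 | starting material
12 | (4S)-2,2-dimethyl-1,3-dioxolane-4-carbaldehyde | CC1(C)OC[C@@H](C=O)O1 | intermediate
13 | (4R)-4-[(1Z)-2-iodoprop-1-en-1-yl]-2,2-dimethyl-1,3-dioxolane | CC1(C)OC[C@@H](/C=C(/C)I)O1 | intermediate
14 | (2R,3Z)-4-iodopent-3-ene-1,2-diol | OC[C@H](O)/C=C(/C)I | intermediate
15 | (2R,3Z)-2-hydroxy-4-iodopent-3-en-1-yl 4-methylbenzenesulfonate | Cc1ccc(cc1)S(=O)(=O)OC[C@H](O)/C=C(/C)I | intermediate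
16 | (2R)-2-[(1Z)-2-iodoprop-1-en-1-yl]oxirane | C1O[C@@H]1/C=C(/C)I | intermediate
17 | (3S,4Z)-5-iodohexa-1,4-dien-3-ol | C=C[C@H](O)/C=C(/C)I | intermediate
18 | 2-(bromomethyl)prop-2-enoic acid | C=C(CBr)C(=O)O | starting material
19 | (3S,4Z)-5-iodohexa-1,4-dien-3-yl 2-(bromomethyl)prop-2-enoate | C=C[C@H](OC(=O)C(=C)CBr)/C=C(/C)I | intermediate
20 | (5S)-3-(bromomethyl)-5-[(1Z)-2-iodoprop-1-en-1-yl]furan-2(5H)-one | O=C1O[C@H](/C=C(/C)I)C=C1CBr | intermediate
21 | (4R,5S)-4-{(1S,3R)-1-hydroxy-3-[(2R,3S)-3-{[(4-methoxybenzyl)oxy]methyl}oxiran-2-yl]-3-[(triethylsilyl)oxy]butyl}-5-[(1Z)-2-iodoprop-1-en-1-yl]-3-methylideneoxolan-2-one | C=C1C(=O)O[C@H](/C=C(/C)I)[C@H]1[C@@H](O)C[C@@](C)(O[Si](CC)(CC)CC)[C@@H]2O[C@H]2COCc2ccc(OC)cc2 | intermediate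
22 | (1R,3R)-1-{(2S,3R)-2-[(1Z)-2-iodoprop-1-en-1-yl]-4-methylidene-5-oxooxolan-3-yl}-3-[(2R,3S)-3-{[(4-methoxybenzyl)oxy]methyl}oxiran-2-yl]-3-[(triethylsilyl)oxy]butyl 2-methylpropanoate | C=C1C(=O)O[C@H](/C=C(/C)I)[C@H]1[C@H](OC(=O)C(C)C)C[C@@](C)(O[Si](CC)(CC)CC)[C@@H]2O[C@H]2COCc2ccc(OC)cc2 | intermediate
23 | (1R,3R)-3-[(2R,3S)-3-(hydroxymethyl)oxiran-2-yl]-1-{(2S,3R)-2-[(1Z)-2-iodoprop-1-en-1-yl]-4-methylidene-5-oxooxolan-3-yl}-3-[(triethylsilyl)oxy]butyl 2-methylpropanoate | C=C1C(=O)O[C@H](/C=C(/C)I)[C@H]1[C@H](OC(=O)C(C)C)C[C@@](C)(O[Si](CC)(CC)CC)[C@@H]2O[C@H]2CO | intermediate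
24 | (1R,3R)-3-[(2R,3R)-3-formyloxiran-2-yl]-1-{(2S,3R)-2-[(1Z)-2-iodoprop-1-en-1-yl]-4-methylidene-5-oxooxolan-3-yl}-3-[(triethylsilyl)oxy]butyl 2-methylpropanoate | C=C1C(=O)O[C@H](/C=C(/C)I)[C@H]1[C@H](OC(=O)C(C)C)C[C@@](C)(O[Si](CC)(CC)CC)[C@@H]2O[C@H]2C=O | intermediate
25 | (1R,2S,3RS,4Z,6R,7R,8R,10R)-1,2-epoxy-3-hydroxy-8-(2-methylpropanoyloxy)-10-[(triethylsilyl)oxy]germacra-4,11(13)-dien-12,6-olide (C3 epimer mixture) | C=C1C(=O)O[C@@H]2/C=C(/C)C(O)[C@@H]3O[C@H]3[C@](C)(O[Si](CC)(CC)CC)C[C@@H](OC(=O)C(C)C)[C@@H]12 | intermediate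
26 | (1R,2R,4Z,6R,7R,8R,10R)-1,2-epoxy-8-(2-methylpropanoyloxy)-3-oxo-10-[(triethylsilyl)oxy]germacra-4,11(13)-dien-12,6-olide | C=C1C(=O)O[C@@H]2/C=C(/C)C(=O)[C@@H]3O[C@H]3[C@](C)(O[Si](CC)(CC)CC)C[C@@H](OC(=O)C(C)C)[C@@H]12 | intermediate
27 | (1R,2R,4Z,6R,7R,8R,10R)-1,2-epoxy-10-hydroxy-8-(2-methylpropanoyloxy)-3-oxogermacra-4,11(13)-dien-12,6-olide | C=C1C(=O)O[C@@H]2/C=C(/C)C(=O)[C@@H]3O[C@H]3[C@](C)(O)C[C@@H](OC(=O)C(C)C)[C@@H]12 | target

## Step count and risks

Total steps: 22. Longest linear sequence: 15 steps (steps 1–8, then 16–22); the butenolide branch is 7 steps (9–15) before the union.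

The three steps most likely to fail:

Step 20, the NHK macrocyclisation. Cr(II) can reductively open an α,β-epoxy aldehyde, and a strained 10-membered ring invites oligomerisation. The fallback sets out from alcohol 23 and comes back at ketone 26, so step 21 is no longer needed. Compound 23 is stannylated with hexamethylditin and Pd(PPh3)4 to the trimethylstannyl alcohol F1 (Me3Sn in place of iodine, Z retained). F1 is oxidised with Dess–Martin periodinane to the stannyl epoxy aldehyde F2, and then under Pinnick conditions to the stannyl epoxy acid F3. Ghosez's reagent turns F3 into the acid chloride F4, which is cyclised at high dilution by an intramolecular acylative Stille coupling (Pd2(dba)3, tri(2-furyl)phosphine, THF, 50 °C). This forms the C3–C4 bond directly at the ketone oxidation level, with retention of the alkene geometry and without any low-valent chromium.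

Step 17, the Mitsunobu inversion. The C8 carbinol is hindered (ring methine on one side, a CH2 next to a quaternary carbon on the other), so elimination or incomplete conversion with the weakly acidic isobutyric acid is possible. The fallback sets out from alcohol 21 and comes back at ester 22. Compound 21 is sulfonylated with chloromethanesulfonyl chloride and pyridine to the C8 chloromethanesulfonate F5. F5 is then displaced with caesium 2-methylpropanoate and 18-crown-6 in toluene at 60 °C, an SN2 inversion with a small, very good leaving group and a naked carboxylate.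

Step 13, the sulfur-ylide homologation. The excess basic ylide may dehydroiodinate the (Z)-iodoalkene (H anti to I) or open the vinyl epoxide in an SN2′ sense. The fallback sets out from diol 14 and comes back at dienol 17. Compound 14 is silylated (TESOTf, 2,6-lutidine) to the bis(triethylsilyl) ether F6. Swern conditions cleave and oxidise only the primary TES ether, giving the α-silyloxy aldehyde F7. F7 is methylenated under non-basic conditions with the Tebbe reagent at −40 °C to the silyl-protected dienol F8, and HF·pyridine then releases 17.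

## Further compounds

F1 | step 20 | trimethylstannyl analogue of 23: (1R,3R)-3-[(2R,3S)-3-(hydroxymethyl)oxiran-2-yl]-1-{4-methylidene-5-oxo-2-[(1Z)-2-(trimethylstannyl)prop-1-en-1-yl]oxolan-3-yl}-3-[(triethylsilyl)oxy]butyl 2-methylpropanoate | C=C1C(=O)O[C@H](/C=C(/C)[Sn](C)(C)C)[C@H]1[C@H](OC(=O)C(C)C)C[C@@](C)(O[Si](CC)(CC)CC)[C@@H]2O[C@H]2CO
F2 | step 20 | stannyl epoxy aldehyde (F1 with CHO in place of CH2OH) | C=C1C(=O)O[C@H](/C=C(/C)[Sn](C)(C)C)[C@H]1[C@H](OC(=O)C(C)C)C[C@@](C)(O[Si](CC)(CC)CC)[C@@H]2O[C@H]2C=O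
F3 | step 20 | stannyl epoxy acid (F1 with CO2H in place of CH2OH) | C=C1C(=O)O[C@H](/C=C(/C)[Sn](C)(C)C)[C@H]1[C@H](OC(=O)C(C)C)C[C@@](C)(O[Si](CC)(CC)CC)[C@@H]2O[C@H]2C(=O)O
F4 | step 20 | stannyl epoxy acid chloride (F1 with COCl in place of CH2OH) | C=C1C(=O)O[C@H](/C=C(/C)[Sn](C)(C)C)[C@H]1[C@H](OC(=O)C(C)C)C[C@@](C)(O[Si](CC)(CC)CC)[C@@H]2O[C@H]2C(=O)Cl
F5 | step 17 | C8 chloromethanesulfonate of 21 (8S) | C=C1C(=O)O[C@H](/C=C(/C)I)[C@H]1[C@@H](OS(=O)(=O)CCl)C[C@@](C)(O[Si](CC)(CC)CC)[C@@H]2O[C@H]2COCc2ccc(OC)cc2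
F6 | step 13 | (2R,3Z)-4-iodo-1,2-bis[(triethylsilyl)oxy]pent-3-ene | CC[Si](CC)(CC)OC[C@H](O[Si](CC)(CC)CC)/C=C(/C)I
F7 | step 13 | (2R,3Z)-4-iodo-2-[(triethylsilyl)oxy]pent-3-enal | O=C[C@H](O[Si](CC)(CC)CC)/C=C(/C)I
F8 | step 13 | triethyl{[(3S,4Z)-5-iodohexa-1,4-dien-3-yl]oxy}silane | C=C[C@H](O[Si](CC)(CC)CC)/C=C(/C)I
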